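The leftover we want is the electrophile still unreacted when the run stops, and with it the nucleophile still free.

electrophile 10 mM; gas 1.9 mM (held); time 6.0 min

    electrophile + nucleophile → acid set free + target (k1 = 15 M⁻¹ s⁻¹)
    nucleophile + acid set free ⇌ protonated nucleophile, settled at all times (K2 = 1.5 × 10⁵ M⁻¹)
    gas ⇌ nucleophile, rate k3*(csat - [nucleophile]) (k3 = 0.040 s⁻¹, csat = 1.9 mM)
    acid set free → by-product carried off (k4 = 0.022 s⁻¹)
    target → over-reaction product (k5 = 0.0098 s⁻¹)

- at the start none of nucleophile is dissolved
- run time (flask): 6.0 min

- part of the electrophile that has reacted at 6.0 min
- share of the unused nucleophile that is free and not bound as protonated nucleophile, at 6.0 min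

Let us ask what an error in each given number would cost. The over-reaction constant costs nothing in c, since it acts on target downstream of the electrophile. The constant of the main reaction costs little at first, because by that step alone, with electrophile as charged, nucleophile has a half-life of 0.077 min, far shorter than the run. The binding constant counts by being large: times the saturation concentration it gives 285, so each electrophile that reacts costs about two nucleophiles, one to react and one to bind the acid. The carry-off constant acts on free acid, which this binding holds down.

The transfer coefficient, the saturation concentration and the charge enter together. While the electrophile stands near its charge, it takes up dissolved nucleophile with a first-order constant of 0.150 s⁻¹, larger than the 0.040 s⁻¹ of transfer, so the gas delivers close to its full 4.56 mM min⁻¹ and transfer is the rate-limiting step of that early stretch. We carry the feed time τ, the time full transfer needs to deliver two nucleophiles per electrophile charged: 4.39 min. The run is longer, at 1.37 τ. As the electrophile thins, nucleophile rises and transfer falls below full, so we expect c close to complete, with a small tail. Our hand gives no figure for that tail or for fr.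

The forecast gave 94.5 % (93.5 % to 95.5 %) and 12.1 % (10.5 % to 13.8 %), holding that “nearly all the acid sits as protonated nucleophile”.

The flask gives 94.5 % and 12.2 %.

In this flask, 3.00 min is 0.683 τ, but less of the electrophile has reacted by then, 56.5 %. The neighbour charged with 25 mM of electrophile, time held, has τ of 11.0 min, longer than the run, so the same reckoning gives 54.7 % reacted. That flask gives 54.6 %, with fr at 1.88 %. The nucleophile taken up in that flask, reacted plus bound plus free, is 25.3 mM against 27.4 mM at full transfer, and 1.93 mM of its acid has been carried off as by-product.

The constants used here are invented; the flask was simulated.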